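**Plan**
Locants follow the target name: O1, C2 (oxirane CH2), spiro C3, C4 (OMe, aryl), C5=O, C6(OMe)=C7(aryl) of the 1-oxaspiro[2.4]hept-6-en-5-one core.
Retrosynthetic cuts, in order: the oxirane (C3 ketone plus CH2 from a sulfur ylide); C6=C7 (ring-closing Horner–Wadsworth–Emmons olefination); C5–C6 (ester plus α-methoxy phosphonate anion); the C3/C7 1,2-dione is unmasked from an alkyne; C3–C4 (alkyne plus aryl α-keto ester).
Forward: the open chain C7≡C3–C4–C5 is assembled, C6 is added as the phosphonate, the alkyne is oxidised, the five-membered carbocycle is closed at C6=C7, the phenols are freed and the oxirane ring is made last.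
Enabling feature: the tetrasubstituted C6=C7 enol-ether double bond of the cyclopentenone, conjugated to the C5 ketone and flanked at C7 by the carbonyl-level carbon C3. An α-methoxy-β-aryl enone is the direct product of an α-methoxy-β-ketophosphonate closing onto an aryl ketone, and only the C7 carbonyl of the 1,2-dione can give a five-membered ring.
Stereochemistry: C4 (R) from a catalytic enantioselective alkynylation (quaternary, cannot epimerise afterwards); C3 (R) by substrate control, the ylide carbon adding to the C3 carbonyl anti to the C4 aryl group while the C5 carbonyl is switched off as a vinylogous phenoxide.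

Key step: step 7

Remark: 1 and 3 are taken as purchasable; the sense of induction in step 3 is assumed to be selectable through the ligand antipode, and the antipode that gives the (R)-carbinol is used.

**Step 1**
Reactants: 1 methyl 2-(4-hydroxyphenyl)-2-oxoacetate
Product: 2 methyl 2-oxo-2-[4-(triisopropylsilyloxy)phenyl]acetate
Conditions: TIPSCl, imidazole, DMF, 0 °C to rt
Reagents that add atoms: chlorotriisopropylsilane CC(C)[Si](Cl)(C(C)C)C(C)C
Why: Silyl ether formation masks the acidic phenol for the base and organolithium steps, and the bulky silyl group should survive NaH and lithium amide yet leave with fluoride.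

**Step 2**
Reactants: 3 4-ethynylphenol
Product: 4 (4-ethynylphenoxy)triisopropylsilane
Conditions: TIPSCl, imidazole, DMF, 0 °C to rt
Reagents that add atoms: chlorotriisopropylsilane CC(C)[Si](Cl)(C(C)C)C(C)C
Why: Silyl ether formation, as in step 1, leaves the terminal alkyne C–H as the only acidic site for the zinc-mediated addition.

**Step 3**
Reactants: 2 methyl 2-oxo-2-[4-(triisopropylsilyloxy)phenyl]acetate; 4 (4-ethynylphenoxy)triisopropylsilane
Product: 5 methyl (2R)-2-hydroxy-2,4-bis[4-(triisopropylsilyloxy)phenyl]but-3-ynoate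
Conditions: Zn(OTf)2 (20 mol%), single-enantiomer 2-(dimethylamino)-1-(4-nitrophenyl)-3-(tert-butyldimethylsilyloxy)propan-1-ol (22 mol%), Et3N (30 mol%), toluene, 70 °C
Reagents that add atoms: none
Why: Catalytic enantioselective alkynylation of an α-keto ester, in which the alkyne, metalated reversibly on zinc, adds to the two-point-bound keto ester inside the chiral amino alkoxide complex, and the ligand selects the carbonyl face that gives the (R) quaternary carbinol (future C4).

**Step 4**
Reactants: 5 methyl (2R)-2-hydroxy-2,4-bis[4-(triisopropylsilyloxy)phenyl]but-3-ynoate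
Product: 7 methyl (2R)-2-methoxy-2,4-bis[4-(triisopropylsilyloxy)phenyl]but-3-ynoate, via sodium alkoxide 6 (not isolated)
Conditions: NaH, MeI, THF, 0 °C to rt
Reagents that add atoms: iodomethane CI
Why: Williamson etherification of the tertiary alkoxide, which has no enolisable position, should give the C4 methyl ether without touching the stereocentre.

**Step 5**
Reactants: 7 methyl (2R)-2-methoxy-2,4-bis[4-(triisopropylsilyloxy)phenyl]but-3-ynoate; 8 diethyl (methoxymethyl)phosphonate
Product: 10 diethyl [(3R)-1,3-dimethoxy-2-oxo-3,5-bis[4-(triisopropylsilyloxy)phenyl]pent-4-yn-1-yl]phosphonate (both C1 epimers), via lithiated phosphonate 9 (not isolated)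
Conditions: 8 (2.5 equiv), LiN(iPr)2 (2.4 equiv), THF, −78 °C; then 7, −78 to −30 °C; aq NH4Cl
Reagents that add atoms: none
Why: Claisen-type acylation of the lithiated α-methoxy phosphonate by the α-alkoxy-activated ester gives the β-ketophosphonate, which is deprotonated by the second equivalent and so protected from over-addition; the new centre at the phosphonate carbon is lost in step 7.

**Step 6**
Reactants: 10 diethyl [(3R)-1,3-dimethoxy-2-oxo-3,5-bis[4-(triisopropylsilyloxy)phenyl]pent-4-yn-1-yl]phosphonate
Product: 11 diethyl [(3R)-1,3-dimethoxy-2,4,5-trioxo-3,5-bis[4-(triisopropylsilyloxy)phenyl]pentyl]phosphonate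
Conditions: KMnO4, NaHCO3, MgSO4, acetone/H2O, 0 °C to rt
Reagents that add atoms: potassium permanganate [K+].[O-][Mn](=O)(=O)=O
Why: Buffered permanganate dioxygenation of a disubstituted alkyne to a 1,2-diketone unmasks the C7 aryl ketone and the C3 ketone at once, the aryl alkyne being the most oxidisable π bond in the molecule.

**Step 7**
Reactants: 11 diethyl [(3R)-1,3-dimethoxy-2,4,5-trioxo-3,5-bis[4-(triisopropylsilyloxy)phenyl]pentyl]phosphonate
Product: 13 (2R)-2,5-dimethoxy-2,4-bis[4-(triisopropylsilyloxy)phenyl]cyclopent-4-ene-1,3-dione, via sodium phosphonate carbanion 12 (not isolated)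
Conditions: NaH, THF, 0 °C to rt
Reagents that add atoms: none
Why: Deprotonation of the α-methoxy-β-ketophosphonate gives the stabilised carbanion 12 at the future C6, which adds to the aryl ketone carbonyl (future C7) of the 1,2-dione, and syn-elimination of diethyl phosphate then delivers the C6=C7 double bond (intramolecular Horner–Wadsworth–Emmons olefination). The closest known reaction type is the base-mediated cyclisation of 2,5-dioxoalkylphosphonates to cyclopentenones. The five-membered carbocycle (C3 to C7) closes by a 5-exo-trig addition to the C7 carbonyl, the enolate double bond lying outside the forming ring. No new stereocentre remains, since the transient centres at C6 and C7 are lost on elimination and the quaternary C4 has no α-hydrogen and cannot epimerise. The step needs site selectivity between the two ketones of the dione, and ring size secures it: attack at the C3 carbonyl would give a strained four-membered ring and is reversible, whereas closure at C7 is made irreversible by loss of phosphate. The position of the enol-ether oxygen is fixed by the reagent carbon, so no ambiguous enol methylation arises, and the non-nucleophilic base avoids retro-Claisen cleavage of the 2,2-disubstituted 1,3-dicarbonyl unit.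

**Step 8**
Reactants: 13 (2R)-2,5-dimethoxy-2,4-bis[4-(triisopropylsilyloxy)phenyl]cyclopent-4-ene-1,3-dione
Product: 14 (2R)-2,4-bis(4-hydroxyphenyl)-2,5-dimethoxycyclopent-4-ene-1,3-dione
Conditions: Bu4NF, AcOH, THF, 0 °C
Reagents that add atoms: none
Why: Fluoride-driven desilylation of the aryl silyl ethers, buffered with acetic acid to spare the base-sensitive non-enolisable 1,3-dione, frees both phenols before the sensitive oxirane exists.

**Step 9**
Reactants: 14 (2R)-2,4-bis(4-hydroxyphenyl)-2,5-dimethoxycyclopent-4-ene-1,3-dione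
Product: 16 (3R,4R)-4,7-bis(4-hydroxyphenyl)-4,6-dimethoxy-1-oxaspiro[2.4]hept-6-en-5-one, via dipotassium bisphenoxide 15 (not isolated)
Conditions: KN(SiMe3)2 (2.1 equiv), THF/DMSO, −20 °C; then ylide from Me3SI and KN(SiMe3)2 (3 equiv), −20 to 0 °C; aq NH4Cl
Reagents that add atoms: trimethylsulfonium iodide C[S+](C)C.[I-]
Why: Corey–Chaykovsky epoxidation, in which the C5 carbonyl of dianion 15 is deactivated as the vinylogous phenoxide of the C7 aryl group, so dimethylsulfonium methylide adds to the C3 ketone with its carbon entering anti to the bulkier C4 aryl group (syn to OMe), and the alkoxide then displaces dimethyl sulfide to place the oxirane oxygen cis to that aryl group, giving (3R).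

**Compound list**
1 | methyl 2-(4-hydroxyphenyl)-2-oxoacetate | COC(=O)C(=O)c1ccc(O)cc1 | starting material
2 | methyl 2-oxo-2-[4-(triisopropylsilyloxy)phenyl]acetate | COC(=O)C(=O)c1ccc(O[Si](C(C)C)(C(C)C)C(C)C)cc1 | intermediate
3 | 4-ethynylphenol | C#Cc1ccc(O)cc1 | starting material
4 | (4-ethynylphenoxy)triisopropylsilane | C#Cc1ccc(O[Si](C(C)C)(C(C)C)C(C)C)cc1 | intermediate
5 | methyl (2R)-2-hydroxy-2,4-bis[4-(triisopropylsilyloxy)phenyl]but-3-ynoate | CC(C)[Si](C(C)C)(C(C)C)Oc1ccc(cc1)C#C[C@](O)(c1ccc(O[Si](C(C)C)(C(C)C)C(C)C)cc1)C(=O)OC | intermediate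
6 | sodium alkoxide of 5 | CC(C)[Si](C(C)C)(C(C)C)Oc1ccc(cc1)C#C[C@]([O-])(c1ccc(O[Si](C(C)C)(C(C)C)C(C)C)cc1)C(=O)OC.[Na+] | intermediate (not isolated)
7 | methyl (2R)-2-methoxy-2,4-bis[4-(triisopropylsilyloxy)phenyl]but-3-ynoate | CC(C)[Si](C(C)C)(C(C)C)Oc1ccc(cc1)C#C[C@](OC)(c1ccc(O[Si](C(C)C)(C(C)C)C(C)C)cc1)C(=O)OC | intermediate
8 | diethyl (methoxymethyl)phosphonate | COCP(=O)(OCC)OCC | starting material
9 | diethyl [lithio(methoxy)methyl]phosphonate | [Li]C(OC)P(=O)(OCC)OCC | intermediate (not isolated)
10 | diethyl [(3R)-1,3-dimethoxy-2-oxo-3,5-bis[4-(triisopropylsilyloxy)phenyl]pent-4-yn-1-yl]phosphonate, both C1 epimers | CC(C)[Si](C(C)C)(C(C)C)Oc1ccc(cc1)C#C[C@](OC)(c1ccc(O[Si](C(C)C)(C(C)C)C(C)C)cc1)C(=O)C(OC)P(=O)(OCC)OCC | intermediate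
11 | diethyl [(3R)-1,3-dimethoxy-2,4,5-trioxo-3,5-bis[4-(triisopropylsilyloxy)phenyl]pentyl]phosphonate, both C1 epimers | CC(C)[Si](C(C)C)(C(C)C)Oc1ccc(cc1)C(=O)C(=O)[C@](OC)(c1ccc(O[Si](C(C)C)(C(C)C)C(C)C)cc1)C(=O)C(OC)P(=O)(OCC)OCC | intermediate
12 | sodium salt of 11, carbanion at the phosphonate carbon | CC(C)[Si](C(C)C)(C(C)C)Oc1ccc(cc1)C(=O)C(=O)[C@](OC)(c1ccc(O[Si](C(C)C)(C(C)C)C(C)C)cc1)C(=O)[C-](OC)P(=O)(OCC)OCC.[Na+] | intermediate (not isolated)
13 | (2R)-2,5-dimethoxy-2,4-bis[4-(triisopropylsilyloxy)phenyl]cyclopent-4-ene-1,3-dione | COC1=C(c2ccc(O[Si](C(C)C)(C(C)C)C(C)C)cc2)C(=O)[C@](OC)(c2ccc(O[Si](C(C)C)(C(C)C)C(C)C)cc2)C1=O | intermediate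
14 | (2R)-2,4-bis(4-hydroxyphenyl)-2,5-dimethoxycyclopent-4-ene-1,3-dione | COC1=C(c2ccc(O)cc2)C(=O)[C@](OC)(c2ccc(O)cc2)C1=O | intermediate
15 | dipotassium bisphenoxide of 14 | COC1=C(c2ccc([O-])cc2)C(=O)[C@](OC)(c2ccc([O-])cc2)C1=O.[K+].[K+] | intermediate (not isolated)
16 | (3R,4R)-4,7-bis(4-hydroxyphenyl)-4,6-dimethoxy-1-oxaspiro[2.4]hept-6-en-5-one | COC1=C(c2ccc(O)cc2)[C@@]2(CO2)[C@](OC)(c2ccc(O)cc2)C1=O | target

**Totals**
Total step count: 9. Longest linear sequence: 8 steps (1 → 2 → 5 → 7 → 10 → 11 → 13 → 14 → 16; the branch 3 → 4 is one step).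

**Steps most likely to fail**

Step 9. The methylene transfer may go to the C5 carbonyl instead of C3, or the ylide may enter from the aryl face. The fallback sets out from 13 and takes the competing carbonyl out by a redox detour. Luche reduction (NaBH4, CeCl3·7H2O, MeOH, −78 °C) should reduce the non-vinylogous carbonyl next to the methoxy-bearing alkene carbon and give the hydroxy enone F1. The only remaining ketone is then epoxidised with the ylide from Me3SI and KN(SiMe3)2 to give the epoxy alcohol F2. Dess–Martin periodinane with NaHCO3 restores the enone in the silylated target F3. Bu4NF/AcOH then removes both silyl groups, and the route is rejoined at 16.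

Step 6. Oxidation at the phosphonate-bearing methine may compete with dioxygenation of the alkyne. The fallback sets out from 7 and closes the same C6=C7 bond by an aldol condensation on a substrate without that methine. The ester is converted with (methoxymethyl)lithium (from Bu3SnCH2OMe and n-BuLi, THF, −78 °C) into the methoxymethyl ketone F4. Buffered KMnO4 then gives the triketone F5. Intramolecular aldol condensation (DBU, toluene, rt) of the only enolisable position onto the aryl ketone returns to the route at 13.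

Step 3. Enantioface discrimination in the alkynylation may be insufficient. The fallback sets out from 2 and 4 and replaces asymmetric catalysis by resolution. The lithium acetylide of 4 (n-BuLi, THF, −78 °C) is added to the ketone of 2 to give the racemic carbinol F6. F6 is separated by preparative chromatography on a chiral stationary phase, and the (R)-enantiomer re-enters the route as 5.

**Further compounds**
F1 | step 9 | (5S)-4-hydroxy-3,5-dimethoxy-2,5-bis[4-(triisopropylsilyloxy)phenyl]cyclopent-2-en-1-one, carbinol configuration not controlled | COC1=C(c2ccc(O[Si](C(C)C)(C(C)C)C(C)C)cc2)C(=O)[C@](OC)(c2ccc(O[Si](C(C)C)(C(C)C)C(C)C)cc2)C1O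
F2 | step 9 | (3R,4S)-4,6-dimethoxy-4,7-bis[4-(triisopropylsilyloxy)phenyl]-1-oxaspiro[2.4]hept-6-en-5-ol, carbinol configuration not controlled | COC1=C(c2ccc(O[Si](C(C)C)(C(C)C)C(C)C)cc2)[C@@]2(CO2)[C@](OC)(c2ccc(O[Si](C(C)C)(C(C)C)C(C)C)cc2)C1O
F3 | step 9 | (3R,4R)-4,6-dimethoxy-4,7-bis[4-(triisopropylsilyloxy)phenyl]-1-oxaspiro[2.4]hept-6-en-5-one | COC1=C(c2ccc(O[Si](C(C)C)(C(C)C)C(C)C)cc2)[C@@]2(CO2)[C@](OC)(c2ccc(O[Si](C(C)C)(C(C)C)C(C)C)cc2)C1=O
F4 | step 6 | (3R)-1,3-dimethoxy-3,5-bis[4-(triisopropylsilyloxy)phenyl]pent-4-yn-2-one | CC(C)[Si](C(C)C)(C(C)C)Oc1ccc(cc1)C#C[C@](OC)(c1ccc(O[Si](C(C)C)(C(C)C)C(C)C)cc1)C(=O)COC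
F5 | step 6 | (3S)-3,5-dimethoxy-1,3-bis[4-(triisopropylsilyloxy)phenyl]pentane-1,2,4-trione | CC(C)[Si](C(C)C)(C(C)C)Oc1ccc(cc1)C(=O)C(=O)[C@](OC)(c1ccc(O[Si](C(C)C)(C(C)C)C(C)C)cc1)C(=O)COC
F6 | step 3 | racemic methyl 2-hydroxy-2,4-bis[4-(triisopropylsilyloxy)phenyl]but-3-ynoate | CC(C)[Si](C(C)C)(C(C)C)Oc1ccc(cc1)C#CC(O)(c1ccc(O[Si](C(C)C)(C(C)C)C(C)C)cc1)C(=O)OC
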